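**Strategy**

The fourteen-membered carbocycle (cembrane numbering: C1 and C2 carry the fused lactone, C9 the acetate) is opened at C5–C6, the one ring bond that joins the two allylic methylenes of the C3=C4/C7=C8 1,5-diene. The key step closes it by intramolecular alkylation: a phenylsulfonyl group at C6 gives an allyl anion that displaces a primary allylic bromide at C5 (14-exo-tet), with the three E-olefins and the C1, C2 and C9 stereocentres already in place. The precursor is an acyclic sulfone bromide; afterwards the sulfone is removed reductively and the α-methylene lactone is built by cyclocarbonylation of a C1 ethynyl group onto the C2 hydroxyl.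

Key step: step 19

Remarks
- Locants C1–C20 follow cembrane numbering of the target: ring C1–C14 (C2 bears the lactone oxygen), C15 = lactone α-carbon, C16 = C=O, C17 = exocyclic CH2, C18/C19/C20 = methyls on C4/C8/C12. TBS = tert-butyldimethylsilyl, TIPS = triisopropylsilyl.
- Remark on the chemistry (assumption): the (R)-configured phosphoric acid in step 5 is assumed to direct Re-face addition to the enal, as it does for aryl and α,β-unsaturated aldehydes; if the sense were opposite, the (S)-acid would be used.

**Route**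

Step 1
Reactants: 1 prenyl bromide (1-bromo-3-methylbut-2-ene); 2 sodium benzenesulfinate
Product: 3 prenyl phenyl sulfone
Conditions: DMF, rt
Reagents that add atoms: none
Why: SN2 S-alkylation of the sulfinate at the primary allylic bromide should give the primary allylic sulfone that later serves as the C6 carbanion precursor.

Step 2
Reactants: 3 prenyl phenyl sulfone
Product: 4 (E)-2-methyl-4-(phenylsulfonyl)but-2-enal
Conditions: SeO2 (1.2 equiv), 1,4-dioxane/H2O (20:1), 90 °C
Reagents that add atoms: selenium dioxide, O=[Se]=O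
Why: Riley allylic oxidation (ene reaction, [2,3]-sigmatropic shift, further oxidation of the allylic alcohol) is expected at the methyl group trans to the chain, which fixes the E geometry of the later C7=C8 bond and delivers C9 as the aldehyde.

Step 3
Reactants: 5 but-2-yn-1-ol
Product: 6 but-2-yn-1-yl methyl carbonate
Conditions: ClCO2Me, pyridine, CH2Cl2, 0 °C
Reagents that add atoms: methyl chloroformate, COC(=O)Cl
Why: O-acylation of the primary propargylic alcohol installs the leaving group for the copper-catalysed borylation.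

Step 4
Reactants: 6 but-2-yn-1-yl methyl carbonate
Product: 7 2-(buta-2,3-dien-2-yl)-4,4,5,5-tetramethyl-1,3,2-dioxaborolane
Conditions: B2pin2 (1.2 equiv), CuCl (5 mol %), NaOtBu (5 mol %), 4,5-bis(diphenylphosphino)-9,9-dimethylxanthene (5 mol %), THF, rt
Reagents that add atoms: bis(pinacolato)diboron, CC1(C)OB(OC1(C)C)B1OC(C)(C)C(C)(C)O1
Why: Copper-catalysed γ-selective (SN2′) borylation of a propargylic carbonate: the boryl–copper species adds to the alkyne carbon remote from the leaving group, and β-oxygen elimination should give the allenylboronate with boron on the methyl-bearing carbon.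

Step 5
Reactants: 4 (E)-2-methyl-4-(phenylsulfonyl)but-2-enal; 7 allenylboronate
Product: 8 (4R,2E)-3-methyl-1-(phenylsulfonyl)oct-2-en-6-yn-4-ol
Conditions: 7 (1.3 equiv), (R)-3,3′-bis(2,4,6-triisopropylphenyl)-1,1′-binaphthyl-2,2′-diyl hydrogen phosphate (10 mol %), 4 Å molecular sieves, toluene, 0 °C; aqueous work-up
Reagents that add atoms: none
Why: Chiral-phosphoric-acid-catalysed allenylboration through a six-membered SE2′ transition state joins the CH2 terminus of the allene to the aldehyde carbon in a 1,2-addition (the boron-bearing carbon becomes the methyl-substituted alkyne carbon), and Re-face attack enforced by the acid should set the (R)-carbinol that becomes C9.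

Step 6
Reactants: 8 homopropargylic alcohol
Product: 9 (4R,2E)-4-(TBSO)-3-methyl-1-(phenylsulfonyl)oct-2-en-6-yne
Conditions: TBSOTf, 2,6-lutidine, CH2Cl2, −78 → 0 °C
Reagents that add atoms: tert-butyldimethylsilyl triflate, CC(C)(C)[Si](C)(C)OS(=O)(=O)C(F)(F)F
Why: Silylation of the secondary alcohol with retention protects C9–OH through the organometallic and basic steps that follow.

Step 7
Reactants: 9 silyl ether
Product: 11 (2E,4R,6E)-4-(TBSO)-7-iodo-3-methyl-1-(phenylsulfonyl)octa-2,6-diene, via alkenylzirconocene chloride 10 (not isolated)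
Conditions: Cp2Zr(H)Cl (2.5 equiv), THF, 50 °C; then I2, 0 °C
Reagents that add atoms: iodine, II
Why: syn-Hydrozirconation of the 2-alkyne equilibrates under excess Cp2Zr(H)Cl to place zirconium on the less hindered methyl-bearing carbon, and iodinolysis with retention should give the (E)-2-iodoalkene that encodes the E geometry of C11=C12.

Step 8
Reactants: 12 ethynyltriisopropylsilane; 13 acrolein
Product: 15 rac-5-(triisopropylsilyl)pent-1-en-4-yn-3-ol, via lithium silylacetylide 14 (not isolated)
Conditions: n-BuLi, THF, −78 °C; then 13, −78 °C; H2O quench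
Reagents that add atoms: none
Why: 1,2-Addition of the lithium acetylide to acrolein at low temperature should give the racemic alkynyl vinyl carbinol.

Step 9
Reactants: 15 racemic carbinol
Product: 16 (S)-5-(triisopropylsilyl)pent-1-en-4-yn-3-ol
Conditions: lipase from Burkholderia cepacia (Amano PS), vinyl acetate, hexane, rt, to just over half conversion; chromatography
Reagents that add atoms: none
Why: Lipase-mediated kinetic resolution by transesterification is expected to acetylate the (R)-enantiomer (large silylethynyl versus medium vinyl group), so the unreacted (S)-alcohol, the later source of the C1 configuration, is recovered.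

Step 10
Reactants: 16 (S)-enynol; 11 vinyl iodide
Product: 18 (3S,6E,9R,10E)-9-(TBSO)-6,10-dimethyl-12-(phenylsulfonyl)-1-(TIPS)dodeca-6,10-dien-1-yn-3-ol, via B-alkyl-9-borabicyclononane borinate 17 (not isolated)
Conditions: 16 (1.4 equiv), 9-borabicyclo[3.3.1]nonane dimer (3 equiv B–H), THF, 0 °C → rt; then 11, PdCl2(dppf) (5 mol %; dppf = 1,1′-bis(diphenylphosphino)ferrocene), AsPh3 (10 mol %), K3PO4 (3 M aq), DMF, rt
Reagents that add atoms: none
Why: Anti-Markovnikov hydroboration of the vinyl group (the hindered silylalkyne is spared, the hydroxyl only consumes one B–H) followed by B-alkyl Suzuki–Miyaura coupling with retention at the iodoalkene should form C12–C13 and the (E)-C11=C12 olefin without touching the carbinol centre.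

Step 11
Reactants: 18 propargylic alcohol
Product: 19 (3S)-methanesulfonate of 18
Conditions: MsCl, Et3N, CH2Cl2, −78 °C
Reagents that add atoms: methanesulfonyl chloride, CS(=O)(=O)Cl
Why: O-Sulfonylation with retention activates the propargylic position for anti-SN2′ ionisation.

Step 12
Reactants: 20 1-(TBSO)propan-2-one; 21 triethyl phosphonoacetate
Product: 22 ethyl (E)-4-(TBSO)-3-methylbut-2-enoate
Conditions: NaH, THF, 0 °C → rt; chromatography
Reagents that add atoms: none
Why: Horner–Wadsworth–Emmons olefination of the ketone is expected to favour the E-enoate (ester trans to the silyloxymethyl group), and any Z-isomer is removed by chromatography.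

Step 13
Reactants: 22 enoate
Product: 23 (E)-4-(TBSO)-3-methylbut-2-en-1-ol
Conditions: i-Bu2AlH (2.2 equiv), CH2Cl2, −78 °C; Rochelle salt work-up
Reagents that add atoms: none
Why: 1,2-Reduction of the conjugated ester to the allylic alcohol leaves the olefin geometry and the silyl ether intact.

Step 14
Reactants: 23 allylic alcohol
Product: 24 (E)-4-(TBSO)-3-methylbut-2-enal
Conditions: MnO2, CH2Cl2, rt
Reagents that add atoms: none
Why: Mild allylic oxidation gives the enal (C2–C5 with C18) without E/Z isomerisation.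

Step 15
Reactants: 19 propargylic mesylate; 24 enal
Product: 26 (2E,4S,5R,8E,11R,12E)-1,11-bis(TBSO)-2,8,12-trimethyl-14-(phenylsulfonyl)-5-(TIPS-ethynyl)tetradeca-2,8,12-trien-4-ol, via allenylindium reagent 25 (not isolated)
Conditions: PdCl2(dppf) (5 mol %), InI (1.5 equiv), THF/HMPA (3:1), rt
Reagents that add atoms: none
Why: Zerovalent palladium (generated from PdCl2(dppf) by InI) should ionise the (S)-mesylate by anti-SN2′ attack, transmetalation to indium gives the configurationally defined (aR)-allenylindium 25, and its cyclic SE2′ addition to the aldehyde should give the anti homopropargylic alcohol, so that C1 (R) arises by chirality transfer from the mesylate and C2 (S) from the anti relationship that later becomes the trans ring fusion.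

Step 16
Reactants: 26 homopropargylic alcohol
Product: 27 tris-TBS ether (C2–OTBS)
Conditions: TBSOTf, 2,6-lutidine, CH2Cl2, −78 → 0 °C
Reagents that add atoms: tert-butyldimethylsilyl triflate, CC(C)(C)[Si](C)(C)OS(=O)(=O)C(F)(F)F
Why: Silylation of C2–OH with retention prevents alkoxide participation (SN2′ epoxide formation, O-alkylation) once C5 carries a leaving group.

Step 17
Reactants: 27 tris-TBS ether
Product: 28 primary allylic alcohol (C5–OH)
Conditions: HF·pyridine, pyridine, THF, 0 °C
Reagents that add atoms: none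
Why: Buffered HF·pyridine should cleave the unhindered primary TBS ether much faster than the two secondary ones and leave the alkynylsilane untouched.

Step 18
Reactants: 28 primary allylic alcohol
Product: 29 primary allylic bromide (C5–Br)
Conditions: CBr4, PPh3, 2,6-lutidine (cat.), CH2Cl2, −20 °C
Reagents that add atoms: carbon tetrabromide, BrC(Br)(Br)Br
Why: Appel bromination proceeds by SN2 displacement of the oxyphosphonium at the primary carbon under near-neutral conditions, so the E-olefin and the silyl ethers should survive.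

Step 19
Reactants: 29 sulfone bromide
Product: 31 macrocyclic sulfone (1R,2S,3E,7E,9R,11E)-2,9-bis(TBSO)-4,8,12-trimethyl-6-(phenylsulfonyl)-1-(TIPS-ethynyl)cyclotetradeca-3,7,11-triene, via potassium sulfonyl carbanion 30 (not isolated)
Conditions: KN(SiMe3)2 (1.3 equiv), THF, −78 → −40 °C; 29 added by syringe pump over 10 h (final concentration 2 mM); NH4Cl quench
Reagents that add atoms: none
Why: KN(SiMe3)2 removes the proton at C6, which is α to the sulfone and allylic to C7=C8, and the sulfonyl-stabilised allyl anion 30 displaces bromide at C5 in an intramolecular SN2 reaction. The closest known reaction type is the intramolecular alkylation of allylic sulfone or sulfide carbanions with allylic halides used for cembranoid macrocycles, the cyclic form of the Julia-type 1,5-diene synthesis. The fourteen-membered carbocycle closes in the 14-exo-tet mode. The only new stereocentre, C6, is not controlled and need not be, because step 20 erases it, while C1, C2 and C9 are untouched. The step needs α- over γ-attack of the anion (C6 versus C8), SN2 over SN2′ attack on the bromide (C5 versus C3) and cyclisation over oligomerisation; these are secured by charge localisation next to sulfur and the fully substituted C8 terminus, by the unhindered primary C5 against a C3 flanked by the C2 silyl ether, and by slow addition at high dilution. Both neighbouring olefins should keep their E geometry because the anion is formed and consumed at low temperature and C3=C4 is not involved in the displacement.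

Step 20
Reactants: 31 macrocyclic sulfone
Product: 32 (1R,2S,3E,7E,9R,11E)-2,9-bis(TBSO)-4,8,12-trimethyl-1-(TIPS-ethynyl)cyclotetradeca-3,7,11-triene
Conditions: PdCl2(dppp) (10 mol %; dppp = 1,3-bis(diphenylphosphino)propane), LiBHEt3 (3 equiv), THF, 0 °C → rt
Reagents that add atoms: none
Why: Palladium-catalysed reductive desulfonylation: zerovalent palladium ionises the allylic sulfone to a π-allyl complex (C6–C7–C8), and hydride should be delivered to the less substituted C6 terminus remote from the C9 silyloxy group, so C7=C8 stays in place with E geometry.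

Step 21
Reactants: 32 bis-silyl ether
Product: 33 (1R,2S,3E,7E,9R,11E)-1-ethynyl-4,8,12-trimethylcyclotetradeca-3,7,11-triene-2,9-diol
Conditions: Bu4NF (5 equiv), THF, rt
Reagents that add atoms: none
Why: Fluoride should cleave both O–Si bonds and the alkynyl C–Si bond in one operation without affecting any stereocentre.

Step 22
Reactants: 33 ethynyl diol
Product: 34 (1R,2S,3E,7E,9R,11E)-9-hydroxycembra-3,7,11,15(17)-tetraen-16,2-olide
Conditions: PdI2 (5 mol %), n-Bu3P (10 mol %), CO (7 atm), MeCN, 75 °C
Reagents that add atoms: carbon monoxide, [C-]#[O+]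
Why: Palladium-catalysed cyclocarbonylation of a homopropargylic alcohol: the C2 hydroxyl and CO form an alkoxycarbonyl–palladium species on divalent palladium that adds syn across the tethered terminal alkyne, and protonolysis of the vinyl–palladium bond should release the α-methylene-γ-butyrolactone with the trans C1/C2 relationship from step 15 unchanged (the remote C9–OH has no alkyne within reach).

Step 23
Reactants: 34 hydroxy lactone
Product: 35 (1R,2S,3E,7E,9R,11E)-9-acetoxycembra-3,7,11,15(17)-tetraen-16,2-olide (target)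
Conditions: Ac2O, pyridine, 4-(dimethylamino)pyridine (cat.), CH2Cl2, 0 °C
Reagents that add atoms: acetic anhydride, CC(=O)OC(C)=O
Why: O-Acetylation of the remaining secondary allylic alcohol with retention at C9 completes the target.

**Compound list**

1 | prenyl bromide (1-bromo-3-methylbut-2-ene) | CC(C)=CCBr | starting material
2 | sodium benzenesulfinate | [Na+].[O-]S(=O)c1ccccc1 | starting material
3 | prenyl phenyl sulfone, [(3-methylbut-2-en-1-yl)sulfonyl]benzene | CC(C)=CCS(=O)(=O)c1ccccc1 | intermediate
4 | (E)-2-methyl-4-(phenylsulfonyl)but-2-enal | O=C/C(C)=C/CS(=O)(=O)c1ccccc1 | intermediate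
5 | but-2-yn-1-ol | CC#CCO | starting material
6 | but-2-yn-1-yl methyl carbonate | CC#CCOC(=O)OC | intermediate
7 | 2-(buta-2,3-dien-2-yl)-4,4,5,5-tetramethyl-1,3,2-dioxaborolane | C=C=C(C)B1OC(C)(C)C(C)(C)O1 | intermediate
8 | (4R,2E)-3-methyl-1-(phenylsulfonyl)oct-2-en-6-yn-4-ol | CC#CC[C@@H](O)/C(C)=C/CS(=O)(=O)c1ccccc1 | intermediate
9 | tert-butyldimethyl{[(4R,2E)-3-methyl-1-(phenylsulfonyl)oct-2-en-6-yn-4-yl]oxy}silane | CC#CC[C@@H](O[Si](C)(C)C(C)(C)C)/C(C)=C/CS(=O)(=O)c1ccccc1 | intermediate
10 | chlorobis(cyclopentadienyl)[(2E,5R,6E)-5-(tert-butyldimethylsilyloxy)-6-methyl-8-(phenylsulfonyl)octa-2,6-dien-2-yl]zirconium (cyclopentadienyl rings drawn η1) | C/C(=C\C[C@@H](O[Si](C)(C)C(C)(C)C)/C(C)=C/CS(=O)(=O)c1ccccc1)[Zr](Cl)(C1C=CC=C1)C1C=CC=C1 | intermediate (not isolated)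
11 | tert-butyl{[(2E,4R,6E)-7-iodo-3-methyl-1-(phenylsulfonyl)octa-2,6-dien-4-yl]oxy}dimethylsilane | C/C(I)=C\C[C@@H](O[Si](C)(C)C(C)(C)C)/C(C)=C/CS(=O)(=O)c1ccccc1 | intermediate
12 | ethynyltriisopropylsilane | C#C[Si](C(C)C)(C(C)C)C(C)C | starting material
13 | acrolein (prop-2-enal) | C=CC=O | starting material
14 | lithium (triisopropylsilyl)acetylide | [Li]C#C[Si](C(C)C)(C(C)C)C(C)C | intermediate (not isolated)
15 | rac-5-(triisopropylsilyl)pent-1-en-4-yn-3-ol | C=CC(O)C#C[Si](C(C)C)(C(C)C)C(C)C | intermediate
16 | (S)-5-(triisopropylsilyl)pent-1-en-4-yn-3-ol | C=C[C@H](O)C#C[Si](C(C)C)(C(C)C)C(C)C | intermediate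
17 | 9-[(3S)-3-(9-borabicyclo[3.3.1]nonan-9-yloxy)-5-(triisopropylsilyl)pent-4-yn-1-yl]-9-borabicyclo[3.3.1]nonane | CC(C)[Si](C(C)C)(C(C)C)C#C[C@@H](OB1C2CCCC1CCC2)CCB1C2CCCC1CCC2 | intermediate (not isolated)
18 | (3S,6E,9R,10E)-9-[(tert-butyldimethylsilyl)oxy]-6,10-dimethyl-12-(phenylsulfonyl)-1-(triisopropylsilyl)dodeca-6,10-dien-1-yn-3-ol | CC(C)[Si](C(C)C)(C(C)C)C#C[C@@H](O)CC/C(C)=C/C[C@@H](O[Si](C)(C)C(C)(C)C)/C(C)=C/CS(=O)(=O)c1ccccc1 | intermediate
19 | (3S,6E,9R,10E)-9-[(tert-butyldimethylsilyl)oxy]-6,10-dimethyl-12-(phenylsulfonyl)-1-(triisopropylsilyl)dodeca-6,10-dien-1-yn-3-yl methanesulfonate | CC(C)[Si](C(C)C)(C(C)C)C#C[C@@H](OS(C)(=O)=O)CC/C(C)=C/C[C@@H](O[Si](C)(C)C(C)(C)C)/C(C)=C/CS(=O)(=O)c1ccccc1 | intermediate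
20 | 1-[(tert-butyldimethylsilyl)oxy]propan-2-one | CC(=O)CO[Si](C)(C)C(C)(C)C | starting material
21 | triethyl phosphonoacetate | CCOC(=O)CP(=O)(OCC)OCC | starting material
22 | ethyl (E)-4-[(tert-butyldimethylsilyl)oxy]-3-methylbut-2-enoate | CCOC(=O)/C=C(\C)CO[Si](C)(C)C(C)(C)C | intermediate
23 | (E)-4-[(tert-butyldimethylsilyl)oxy]-3-methylbut-2-en-1-ol | OC/C=C(\C)CO[Si](C)(C)C(C)(C)C | intermediate
24 | (E)-4-[(tert-butyldimethylsilyl)oxy]-3-methylbut-2-enal | O=C/C=C(\C)CO[Si](C)(C)C(C)(C)C | intermediate
25 | (aR)-allenylindium iodide methanesulfonate from 19 (indium on the silyl-bearing allene carbon; the axial configuration aR is not encoded in the SMILES) | CC(C)[Si](C(C)C)(C(C)C)C(=C=CCC/C(C)=C/C[C@@H](O[Si](C)(C)C(C)(C)C)/C(C)=C/CS(=O)(=O)c1ccccc1)[In](I)OS(C)(=O)=O | intermediate (not isolated)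
26 | (2E,4S,5R,8E,11R,12E)-1,11-bis[(tert-butyldimethylsilyl)oxy]-2,8,12-trimethyl-14-(phenylsulfonyl)-5-[(triisopropylsilyl)ethynyl]tetradeca-2,8,12-trien-4-ol | CC(C)(C)[Si](C)(C)OC/C(C)=C/[C@H](O)[C@@H](C#C[Si](C(C)C)(C(C)C)C(C)C)CC/C(C)=C/C[C@@H](O[Si](C)(C)C(C)(C)C)/C(C)=C/CS(=O)(=O)c1ccccc1 | intermediate
27 | (2E,4S,5R,8E,11R,12E)-1,4,11-tris[(tert-butyldimethylsilyl)oxy]-2,8,12-trimethyl-14-(phenylsulfonyl)-5-[(triisopropylsilyl)ethynyl]tetradeca-2,8,12-triene | CC(C)(C)[Si](C)(C)OC/C(C)=C/[C@H](O[Si](C)(C)C(C)(C)C)[C@@H](C#C[Si](C(C)C)(C(C)C)C(C)C)CC/C(C)=C/C[C@@H](O[Si](C)(C)C(C)(C)C)/C(C)=C/CS(=O)(=O)c1ccccc1 | intermediate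
28 | (2E,4S,5R,8E,11R,12E)-4,11-bis[(tert-butyldimethylsilyl)oxy]-2,8,12-trimethyl-14-(phenylsulfonyl)-5-[(triisopropylsilyl)ethynyl]tetradeca-2,8,12-trien-1-ol | OC/C(C)=C/[C@H](O[Si](C)(C)C(C)(C)C)[C@@H](C#C[Si](C(C)C)(C(C)C)C(C)C)CC/C(C)=C/C[C@@H](O[Si](C)(C)C(C)(C)C)/C(C)=C/CS(=O)(=O)c1ccccc1 | intermediate
29 | (2E,4S,5R,8E,11R,12E)-1-bromo-4,11-bis[(tert-butyldimethylsilyl)oxy]-2,8,12-trimethyl-14-(phenylsulfonyl)-5-[(triisopropylsilyl)ethynyl]tetradeca-2,8,12-triene | BrC/C(C)=C/[C@H](O[Si](C)(C)C(C)(C)C)[C@@H](C#C[Si](C(C)C)(C(C)C)C(C)C)CC/C(C)=C/C[C@@H](O[Si](C)(C)C(C)(C)C)/C(C)=C/CS(=O)(=O)c1ccccc1 | intermediate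
30 | potassium salt of 29 deprotonated at the sulfonyl-bearing carbon (C6) | [K+].BrC/C(C)=C/[C@H](O[Si](C)(C)C(C)(C)C)[C@@H](C#C[Si](C(C)C)(C(C)C)C(C)C)CC/C(C)=C/C[C@@H](O[Si](C)(C)C(C)(C)C)/C(C)=C/[CH-]S(=O)(=O)c1ccccc1 | intermediate (not isolated)
31 | (1R,2S,3E,7E,9R,11E)-2,9-bis[(tert-butyldimethylsilyl)oxy]-4,8,12-trimethyl-6-(phenylsulfonyl)-1-[(triisopropylsilyl)ethynyl]cyclotetradeca-3,7,11-triene (cembrane ring numbering; both C6 epimers) | C1[C@H](C#C[Si](C(C)C)(C(C)C)C(C)C)[C@@H](O[Si](C)(C)C(C)(C)C)/C=C(\C)CC(S(=O)(=O)c2ccccc2)/C=C(\C)[C@H](O[Si](C)(C)C(C)(C)C)C/C=C(\C)C1 | intermediate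
32 | (1R,2S,3E,7E,9R,11E)-2,9-bis[(tert-butyldimethylsilyl)oxy]-4,8,12-trimethyl-1-[(triisopropylsilyl)ethynyl]cyclotetradeca-3,7,11-triene (cembrane ring numbering) | C1[C@H](C#C[Si](C(C)C)(C(C)C)C(C)C)[C@@H](O[Si](C)(C)C(C)(C)C)/C=C(\C)CC/C=C(\C)[C@H](O[Si](C)(C)C(C)(C)C)C/C=C(\C)C1 | intermediate
33 | (1R,2S,3E,7E,9R,11E)-1-ethynyl-4,8,12-trimethylcyclotetradeca-3,7,11-triene-2,9-diol (cembrane ring numbering) | C1[C@H](C#C)[C@@H](O)/C=C(\C)CC/C=C(\C)[C@H](O)C/C=C(\C)C1 | intermediate
34 | (1R,2S,3E,7E,9R,11E)-9-hydroxycembra-3,7,11,15(17)-tetraen-16,2-olide | C=C1C(=O)O[C@H]2/C=C(\C)CC/C=C(\C)[C@H](O)C/C=C(\C)CC[C@H]12 | intermediate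
35 | (1R,2S,3E,7E,9R,11E)-9-acetoxycembra-3,7,11,15(17)-tetraen-16,2-olide | C=C1C(=O)O[C@H]2/C=C(\C)CC/C=C(\C)[C@H](OC(C)=O)C/C=C(\C)CC[C@H]12 | target

**Step count and risks**

Total step count: 23. Longest linear sequence: 16 steps (1, 2, 5, 6, 7, 10, 11, 15, 16, 17, 18, 19, 20, 21, 22, 23).

Steps most likely to fail:

1. Step 19 (macrocyclisation). What may go wrong: intermolecular alkylation leading to oligomers, base-induced 1,4-elimination (loss of the C9 silyloxy group from the anion or of HBr from the bromide), or sluggish closure at high dilution. Fallback, setting out from 28 and returning at 31: the primary alcohol is converted with methyl chloroformate and pyridine into the allylic methyl carbonate F1. The sulfone is deprotonated with NaN(SiMe3)2 at −78 °C and the anion is added slowly to Pd(PPh3)4 and 1,2-bis(diphenylphosphino)ethane in THF at 50 °C. Zerovalent palladium ionises the carbonate to a π-allyl complex spanning C3–C5, and the sulfonyl carbanion should attack the less hindered C5 terminus remote from the C2 silyl ether (Tsuji–Trost macrocyclisation), giving 31. This replaces the SN2 displacement by a metal-templated allylic alkylation that tolerates higher concentration.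

2. Step 5 (catalytic asymmetric allenylboration). What may go wrong: poor facial selectivity or low turnover with the methyl-substituted allenylboronate on this enal. Fallback, setting out from 4 and returning at 8: uncatalysed allenylboration of 4 with 7 in toluene should give the racemic homopropargylic alcohol F2. Oxidation with Dess–Martin periodinane (NaHCO3 buffer) gives the enone F3. Corey–Bakshi–Shibata reduction with (S)-1-methyl-3,3-diphenyltetrahydro-1H,3H-pyrrolo[1,2-c][1,3,2]oxazaborole and BH3·SMe2 at −30 °C, in which the α-methylalkenyl group acts as the large substituent, should give the (R)-alcohol 8.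

3. Step 22 (cyclocarbonylation). What may go wrong: palladium-induced isomerisation or ionisation at the free allylic C9 alcohol or the 1,5-diene units, or incomplete CO incorporation. Fallback, setting out from 33 and returning at 34: anti-Markovnikov hydroboration of the ethynyl group with dicyclohexylborane (excess, since both hydroxyls consume borane) and NaBO3 oxidation should give the aldehyde, which closes onto the C2 hydroxyl as the lactol F4. N-Iodosuccinimide with Bu4NI should oxidise the lactol selectively to the saturated trans-lactone F5. Deprotonation with LiN(i-Pr)2 (3 equiv) and trapping of the lactone enolate with dimethylmethyleneammonium iodide should give the Mannich base F6. Quaternisation with MeI and elimination with NaHCO3 installs the exocyclic methylene and gives 34.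

Further compounds

F1 | step 19 | (2E,4S,5R,8E,11R,12E)-4,11-bis[(tert-butyldimethylsilyl)oxy]-2,8,12-trimethyl-14-(phenylsulfonyl)-5-[(triisopropylsilyl)ethynyl]tetradeca-2,8,12-trien-1-yl methyl carbonate | COC(=O)OC/C(C)=C/[C@H](O[Si](C)(C)C(C)(C)C)[C@@H](C#C[Si](C(C)C)(C(C)C)C(C)C)CC/C(C)=C/C[C@@H](O[Si](C)(C)C(C)(C)C)/C(C)=C/CS(=O)(=O)c1ccccc1
F2 | step 5 | rac-(E)-3-methyl-1-(phenylsulfonyl)oct-2-en-6-yn-4-ol | CC#CCC(O)/C(C)=C/CS(=O)(=O)c1ccccc1
F3 | step 5 | (E)-3-methyl-1-(phenylsulfonyl)oct-2-en-6-yn-4-one | CC#CCC(=O)/C(C)=C/CS(=O)(=O)c1ccccc1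
F4 | step 22 | (1R,2R,3E,7E,9R,11E)-2,16-epoxy-17-norcembra-3,7,11-triene-9,16-diol (lactol, both anomers; same spatial arrangement at C1, C2 and C9 as 34) | C1C(O)O[C@H]2/C=C(\C)CC/C=C(\C)[C@H](O)C/C=C(\C)CC[C@H]12
F5 | step 22 | (1R,2R,3E,7E,9R,11E)-9-hydroxy-17-norcembra-3,7,11-trien-16,2-olide (same spatial arrangement at C1, C2 and C9 as 34) | C1C(=O)O[C@H]2/C=C(\C)CC/C=C(\C)[C@H](O)C/C=C(\C)CC[C@H]12
F6 | step 22 | (1R,2R,3E,7E,9R,11E)-17-(dimethylamino)-9-hydroxy-15,17-dihydrocembra-3,7,11-trien-16,2-olide (C15 epimers; same spatial arrangement at C1, C2 and C9 as 34) | CN(C)CC1C(=O)O[C@H]2/C=C(\C)CC/C=C(\C)[C@H](O)C/C=C(\C)CC[C@H]12
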